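The constants belong to no real substance; the flask was simulated.

Ask what part of the charge can end as target, and wall it in from both sides before any result is seen.

starting material 0.44 M; first nucleophile 2.20 M; gas 55 mM (held); time 1.0 h

    starting material → intermediate (k1 = 8.04 × 10⁻⁴ s⁻¹)
    first nucleophile + intermediate → target (k2 = 0.446 L mol⁻¹ s⁻¹)
    second nucleophile + intermediate → other capture product (k3 = 23.3 L mol⁻¹ s⁻¹)
    gas ⇌ second nucleophile, rate k4*(csat - [second nucleophile]) (k4 = 0.0121 s⁻¹, csat = 55 mM)

- at 1.0 h, what has stopped the reaction, if anything has (all of the starting material has reacted / the first nucleophile has run out first / it is still moving)
- how much target there is at 1.0 h, in percent of the starting material charged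

- at the start none of second nucleophile is dissolved
- the reaction counts as stopped when no species that holds the starting material changes by six tenths of a point or more over the second half of the time
- run time (flask): 1.0 h

Start with the conversion. The first step runs on its own, so by 1.0 h a fraction 94.5 % of the starting material has passed into the intermediate. The starting material still falls by 18 percentage points over the second half, so I call the flask still moving. Each capture is pseudo-first-order in the intermediate, so k2·c(first nucleophile) and k3·c(second nucleophile) divide it.

For the ceiling, give the target all of that conversion, then tighten. The transfer has a time constant of about 82.6 s, and second nucleophile is used at about k1·cA or less, so after that time I take c(second nucleophile) to stay at about 25.8 mM or above. That caps the target's share at 62.0 %, and with the passage during the lag the ceiling is about 61.1 %.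

For the floor, c(second nucleophile) stays at or below csat, and c(first nucleophile) cannot fall below cB minus cA, which gives 35.9 %. Tighten with the ceiling: c(first nucleophile) stays above 1.93 M. The target's share at that level against saturation, 40.2 %, is the floor share. Multiplied by the conversion, it gives 38.0 %.

The forecast says it is still moving, with 45.5 % of target, holding that the split is about even “The intermediate splits roughly evenly between the first nucleophile and the dissolved gas”. Its target figure lies inside my bracket.

The flask gives it is still moving, with 45.5 % of target. For a miss of 5 points, the target would need first nucleophile charged at 1.75 M or 2.76 M, all else held, or the time cut to 0.604 h, all amounts held.

At 0.221 h in this flask the intermediate's half-life is 0.012 min by the first nucleophile and 0.011 min by the second, so the target's share of the capture at that moment is 46.4 %, above the floor share.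

Left until 25 min, the same flask has the floor share times its conversion as floor, 28.2 %; it gives 35.1 %.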